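**Retrosynthetic overview**
1. Endgame: moracin Q ⇐ removal of three O-benzyl groups ⇐ Meinwald hydride shift of the epoxide of a C4-prenyl group (this creates CH2–CO–CHMe2) ⇐ 4-prenyl-5-methoxybenzofuran.
2. C4–CH2 bond: aromatic Claisen shift of a 5-O-(1,1-dimethylallyl) ether. Of the two carbons ortho to O5, C6 is occupied by OBn, so only C4 can take the prenyl group.
3. Core feature: the neighbouring benzenoid carbons C3a and C7a hold C3 and O1, and O1–C2(Ar)=C3 is the enolate of a 3,5-dioxygenated acetophenone. Both bonds (C3–C3a and O1–C7a) are cut together, giving that ketone and a 1-bromo-2-iodoarene.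
4. Dihalide: from catechol monobenzyl ether by bromination para to OH, MOM protection, then iodination para to OBn. Iodine marks the future C3a and bromine the future C7a.
5. Ring order: both benzene rings are purchased; the furan ring is the only ring made (step 5).

Key step: step 5

Remark: the target has no stereocentre. The two transient stereocentres of the route (Claisen dienone, epoxide) form as racemates and are erased in the same or the next step. Benzofuran numbering (O1, C2, C3, C3a, C4–C7, C7a) is used throughout.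

**Step 1**
Reactants: 1 2-(benzyloxy)phenol
Product: 2 2-(benzyloxy)-4-bromophenol
Conditions: NBS (1.0 equiv), MeCN, 0 °C, dark
Reagents that add atoms: N-bromosuccinimide, O=C1CCC(=O)N1Br
Why: Electrophilic aromatic bromination: the free hydroxyl is the strongest donor on the ring and NBS in MeCN brominates guaiacol-type phenols para to it, which puts bromine on the carbon that becomes C7a.

**Step 2**
Reactants: 2 2-(benzyloxy)-4-bromophenol
Product: 3 2-(benzyloxy)-4-bromo-1-(methoxymethoxy)benzene
Conditions: MOMCl, K2CO3, acetone, 0 °C → rt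
Reagents that add atoms: chloromethyl methyl ether (MOMCl), COCCl
Why: Williamson-type O-alkylation of the phenoxide with an α-chloro ether gives the MOM acetal, which levels the two oxygen donors for step 3, withstands NaOtBu at 110 °C in step 5 and can later be removed without touching benzyl ethers.

**Step 3**
Reactants: 3 2-(benzyloxy)-4-bromo-1-(methoxymethoxy)benzene
Product: 4 1-(benzyloxy)-5-bromo-4-iodo-2-(methoxymethoxy)benzene
Conditions: I2, AgO2CCF3, solid NaHCO3, CHCl3, 0 °C, dark
Reagents that add atoms: iodine, II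
Why: Electrophilic aromatic iodination by CF3CO2I generated from I2 and AgO2CCF3: 4-halo-1,2-dialkoxybenzenes react at the remaining position para to an alkoxy group (here para to OBn, next to Br), since the other two CH sites are only ortho-activated and one is squeezed between OBn and Br, while NaHCO3 takes up the acid and shields the MOM acetal.

**Step 4**
Reactants: 5 1-(3,5-dihydroxyphenyl)ethanone
Product: 6 1-[3,5-bis(benzyloxy)phenyl]ethanone
Conditions: BnBr (2.3 equiv), K2CO3, acetone, reflux
Reagents that add atoms: benzyl bromide, BrCc1ccccc1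
Why: Williamson ether synthesis: K2CO3 deprotonates the phenols but not the methyl ketone, so both hydroxyls are benzylated without C-alkylation.

**Step 5**
Reactants: 4 1-(benzyloxy)-5-bromo-4-iodo-2-(methoxymethoxy)benzene; 6 1-[3,5-bis(benzyloxy)phenyl]ethanone (1.2 equiv)
Product: 8 6-(benzyloxy)-2-[3,5-bis(benzyloxy)phenyl]-5-(methoxymethoxy)benzofuran, via α-(2-bromoaryl) ketone 7 (not isolated)
Conditions: Pd2(dba)3 (2.5 mol %), DPEphos (6 mol %), NaOtBu (2.8 equiv), degassed toluene, 80 °C then 110 °C
Reagents that add atoms: none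
Why: Zerovalent palladium carrying the wide-bite-angle diphosphine adds oxidatively to the C–I bond of 4, the sodium enolate of 6 replaces iodide on divalent palladium, and C–C reductive elimination forms C3–C3a (Buchwald–Hartwig-type ketone α-arylation) to give 7. Ketone 7 is a deoxybenzoin and far more acidic than 6, so the remaining base converts it at once into its Z-enolate, in which the oxygen lies cis to the bromoaryl ring. Oxidative addition into the adjacent C–Br bond then gives a six-membered oxapalladacycle (Pd, C7a, C3a, C3, C2, O1), and C–O reductive elimination contracts it to the five-membered furan ring with the enolate double bond ending up endocyclic as C2=C3. The closest known reaction type is the palladium-catalysed benzofuran synthesis from enolisable ketones and 1,2-dihaloarenes, whose second half is the known intramolecular enolate O-arylation of α-(2-bromoaryl) ketones. The selectivity needed is positional (carbon at C3a, oxygen at C7a), and it is secured by the much faster insertion into C–I than into C–Br, the two sites being otherwise alike (each para to one alkoxy group and flanked by one CH). A second arylation at the CH2 of 7 is held back by the slight excess of 6, which has only one enolisable position, and by the intramolecular closure competing favourably with another intermolecular coupling; no stereocentre is formed.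

**Step 6**
Reactants: 8 6-(benzyloxy)-2-[3,5-bis(benzyloxy)phenyl]-5-(methoxymethoxy)benzofuran
Product: 9 6-(benzyloxy)-2-[3,5-bis(benzyloxy)phenyl]benzofuran-5-ol
Conditions: conc. aq. HCl (cat.), MeOH–THF, 50 °C
Reagents that add atoms: none
Why: Acid-catalysed transacetalisation: the MOM acetal ionises under dilute HCl and is carried off by methanol, whereas aryl benzyl ethers and the benzofuran are inert under these conditions.

**Step 7**
Reactants: 9 6-(benzyloxy)-2-[3,5-bis(benzyloxy)phenyl]benzofuran-5-ol; 10 3-chloro-3-methylbut-1-yne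
Product: 11 6-(benzyloxy)-2-[3,5-bis(benzyloxy)phenyl]-5-[(2-methylbut-3-yn-2-yl)oxy]benzofuran
Conditions: DBU, CuCl2·2H2O (1 mol %), MeCN–THF, 0 °C
Reagents that add atoms: none
Why: Copper-catalysed propargylic etherification of a phenol with a tertiary propargyl chloride runs through a copper-stabilised propargyl cation at 0 °C, well below the temperature at which the aryl propargyl ether would rearrange to a chromene.

**Step 8**
Reactants: 11 6-(benzyloxy)-2-[3,5-bis(benzyloxy)phenyl]-5-[(2-methylbut-3-yn-2-yl)oxy]benzofuran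
Product: 12 6-(benzyloxy)-2-[3,5-bis(benzyloxy)phenyl]-5-[(2-methylbut-3-en-2-yl)oxy]benzofuran
Conditions: H2 (1 atm), Pd/CaCO3 poisoned with Pb(OAc)2, quinoline, EtOAc, rt
Reagents that add atoms: none
Why: Lindlar semi-hydrogenation: lead- and quinoline-poisoned palladium reduces the terminal alkyne to the vinyl group and stops there, and it is too inactive to hydrogenolyse benzyl or tertiary allyl ethers.

**Step 9**
Reactants: 12 6-(benzyloxy)-2-[3,5-bis(benzyloxy)phenyl]-5-[(2-methylbut-3-en-2-yl)oxy]benzofuran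
Product: 14 6-(benzyloxy)-2-[3,5-bis(benzyloxy)phenyl]-4-(3-methylbut-2-en-1-yl)benzofuran-5-ol, via C4-prenyl cyclohexadienone 13 (not isolated)
Conditions: PhNEt2, 120 °C, argon
Reagents that add atoms: none
Why: Aromatic Claisen rearrangement: the [3,3]-shift can only reach C4 because the other ortho carbon C6 carries OBn, the allyl unit is inverted so that the 1,1-dimethylallyl ether delivers a prenyl group, dienone 13 tautomerises at once to phenol 14, and the basic solvent suppresses acid-catalysed chroman formation.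

**Step 10**
Reactants: 14 6-(benzyloxy)-2-[3,5-bis(benzyloxy)phenyl]-4-(3-methylbut-2-en-1-yl)benzofuran-5-ol
Product: 15 6-(benzyloxy)-2-[3,5-bis(benzyloxy)phenyl]-5-methoxy-4-(3-methylbut-2-en-1-yl)benzofuran
Conditions: MeI, K2CO3, DMF, rt → 40 °C
Reagents that add atoms: iodomethane, CI
Why: Williamson O-methylation of the only free phenol, in which the small electrophile copes with the flanking prenyl and benzyloxy groups.

**Step 11**
Reactants: 15 6-(benzyloxy)-2-[3,5-bis(benzyloxy)phenyl]-5-methoxy-4-(3-methylbut-2-en-1-yl)benzofuran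
Product: 16 6-(benzyloxy)-2-[3,5-bis(benzyloxy)phenyl]-4-[(3,3-dimethyloxiran-2-yl)methyl]-5-methoxybenzofuran (racemic)
Conditions: mCPBA (1.05 equiv), CH2Cl2, 0 °C
Reagents that add atoms: 3-chloroperoxybenzoic acid (mCPBA), OOC(=O)c1cccc(Cl)c1
Why: Prilezhaev epoxidation: the isolated trisubstituted alkene is the most nucleophilic π-bond and should take up one equivalent of peracid faster than the aromatic C2=C3 bond of the benzofuran, and the new stereocentre forms as a racemate that is erased in step 12.

**Step 12**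
Reactants: 16 6-(benzyloxy)-2-[3,5-bis(benzyloxy)phenyl]-4-[(3,3-dimethyloxiran-2-yl)methyl]-5-methoxybenzofuran
Product: 17 1-{6-(benzyloxy)-2-[3,5-bis(benzyloxy)phenyl]-5-methoxybenzofuran-4-yl}-3-methylbutan-2-one
Conditions: BF3·OEt2 (0.3 equiv), CH2Cl2, −78 → −30 °C
Reagents that add atoms: none
Why: Meinwald rearrangement: BF3 opens the epoxide at its tertiary carbon and a 1,2-hydride shift from the adjacent CH–O carbon gives the isopropyl ketone, the same reaction type that turns prenyl-arene epoxides of the coumarin series into 3-methyl-2-oxobutyl arenes.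

**Step 13**
Reactants: 17 1-{6-(benzyloxy)-2-[3,5-bis(benzyloxy)phenyl]-5-methoxybenzofuran-4-yl}-3-methylbutan-2-one
Product: 18 moracin Q, 1-[2-(3,5-dihydroxyphenyl)-6-hydroxy-5-methoxybenzofuran-4-yl]-3-methylbutan-2-one
Conditions: H2 (1 atm), 10% Pd/C, EtOAc–MeOH, rt
Reagents that add atoms: none
Why: Catalytic hydrogenolysis of the three aryl benzyl ethers over Pd/C at 1 atm, conditions under which the dialkyl ketone, the methyl ether and the 2-arylbenzofuran should not be reduced.

**Compound list**
1 | 2-(benzyloxy)phenol | Oc1ccccc1OCc1ccccc1 | starting material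
2 | 2-(benzyloxy)-4-bromophenol | Oc1ccc(Br)cc1OCc1ccccc1 | intermediate
3 | 2-(benzyloxy)-4-bromo-1-(methoxymethoxy)benzene | COCOc1ccc(Br)cc1OCc1ccccc1 | intermediate
4 | 1-(benzyloxy)-5-bromo-4-iodo-2-(methoxymethoxy)benzene | COCOc1cc(I)c(Br)cc1OCc1ccccc1 | intermediate
5 | 1-(3,5-dihydroxyphenyl)ethanone | CC(=O)c1cc(O)cc(O)c1 | starting material
6 | 1-[3,5-bis(benzyloxy)phenyl]ethanone | CC(=O)c1cc(OCc2ccccc2)cc(OCc2ccccc2)c1 | intermediate
7 | 2-[4-(benzyloxy)-2-bromo-5-(methoxymethoxy)phenyl]-1-[3,5-bis(benzyloxy)phenyl]ethanone (not isolated) | COCOc1cc(CC(=O)c2cc(OCc3ccccc3)cc(OCc3ccccc3)c2)c(Br)cc1OCc1ccccc1 | intermediate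
8 | 6-(benzyloxy)-2-[3,5-bis(benzyloxy)phenyl]-5-(methoxymethoxy)benzofuran | COCOc1cc2cc(-c3cc(OCc4ccccc4)cc(OCc4ccccc4)c3)oc2cc1OCc1ccccc1 | intermediate
9 | 6-(benzyloxy)-2-[3,5-bis(benzyloxy)phenyl]benzofuran-5-ol | Oc1cc2cc(-c3cc(OCc4ccccc4)cc(OCc4ccccc4)c3)oc2cc1OCc1ccccc1 | intermediate
10 | 3-chloro-3-methylbut-1-yne | C#CC(C)(C)Cl | starting material
11 | 6-(benzyloxy)-2-[3,5-bis(benzyloxy)phenyl]-5-[(2-methylbut-3-yn-2-yl)oxy]benzofuran | C#CC(C)(C)Oc1cc2cc(-c3cc(OCc4ccccc4)cc(OCc4ccccc4)c3)oc2cc1OCc1ccccc1 | intermediate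
12 | 6-(benzyloxy)-2-[3,5-bis(benzyloxy)phenyl]-5-[(2-methylbut-3-en-2-yl)oxy]benzofuran | C=CC(C)(C)Oc1cc2cc(-c3cc(OCc4ccccc4)cc(OCc4ccccc4)c3)oc2cc1OCc1ccccc1 | intermediate
13 | 6-(benzyloxy)-2-[3,5-bis(benzyloxy)phenyl]-4-(3-methylbut-2-en-1-yl)benzofuran-5(4H)-one (racemic at C4, not isolated) | O=C1C(OCc2ccccc2)=Cc2oc(-c3cc(OCc4ccccc4)cc(OCc4ccccc4)c3)cc2C1CC=C(C)C | intermediate
14 | 6-(benzyloxy)-2-[3,5-bis(benzyloxy)phenyl]-4-(3-methylbut-2-en-1-yl)benzofuran-5-ol | CC(C)=CCc1c(O)c(OCc2ccccc2)cc2oc(-c3cc(OCc4ccccc4)cc(OCc4ccccc4)c3)cc12 | intermediate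
15 | 6-(benzyloxy)-2-[3,5-bis(benzyloxy)phenyl]-5-methoxy-4-(3-methylbut-2-en-1-yl)benzofuran | COc1c(OCc2ccccc2)cc2oc(-c3cc(OCc4ccccc4)cc(OCc4ccccc4)c3)cc2c1CC=C(C)C | intermediate
16 | 6-(benzyloxy)-2-[3,5-bis(benzyloxy)phenyl]-4-[(3,3-dimethyloxiran-2-yl)methyl]-5-methoxybenzofuran (racemic) | COc1c(OCc2ccccc2)cc2oc(-c3cc(OCc4ccccc4)cc(OCc4ccccc4)c3)cc2c1CC1OC1(C)C | intermediate
17 | 1-{6-(benzyloxy)-2-[3,5-bis(benzyloxy)phenyl]-5-methoxybenzofuran-4-yl}-3-methylbutan-2-one | COc1c(OCc2ccccc2)cc2oc(-c3cc(OCc4ccccc4)cc(OCc4ccccc4)c3)cc2c1CC(=O)C(C)C | intermediate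
18 | moracin Q | COc1c(O)cc2oc(-c3cc(O)cc(O)c3)cc2c1CC(=O)C(C)C | target

**Step count and risks**
Total step count: 13.
Longest linear sequence: 12 steps (steps 1–3 and 5–13, from 2-(benzyloxy)phenol).

Steps most likely to fail:

Step 5.
- The domino may stall after the C-arylation because the electron-rich C–Br bond inserts slowly.
- The bromide may be reduced instead of closing.
- The activated methylene may be arylated a second time.
- The methyl ketone may self-condense under NaOtBu.

The fallback sets out from 4 and 6 and comes back at 8. It builds the furan from an alkyne instead of an enolate.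
- Ketone 6 is enolised with lithium diisopropylamide and trapped with ClP(O)(OEt)2 to give diethyl 1-[3,5-bis(benzyloxy)phenyl]ethenyl phosphate F1.
- More lithium diisopropylamide eliminates the phosphate to give 1,3-bis(benzyloxy)-5-ethynylbenzene F2.
- Sonogashira coupling with 4 (PdCl2(PPh3)2, CuI, Et3N, rt) engages only the C–I bond and gives 1-(benzyloxy)-4-{[3,5-bis(benzyloxy)phenyl]ethynyl}-5-bromo-2-(methoxymethoxy)benzene F3.
- Palladium-catalysed hydroxylation of the bromide (Pd2(dba)3, tBuXPhos, KOH, dioxane–H2O, 100 °C) gives 5-(benzyloxy)-2-{[3,5-bis(benzyloxy)phenyl]ethynyl}-4-(methoxymethoxy)phenol F4.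
- The phenoxide of F4 closes 5-endo-dig in the same pot to 8.

Step 12.
- The tertiary cation may be captured by the nucleophilic C3, which sits peri to C4, in a Friedel–Crafts ring closure.
- It may instead be captured by the 5-methoxy oxygen.
- The arylmethyl group may migrate in place of hydride.

The fallback sets out from 15 and comes back at 17, bypassing the epoxide altogether.
- Hydroboration–oxidation (BH3·THF, 0 °C; then NaOH, H2O2) places oxygen on the less substituted alkene carbon and gives 1-{6-(benzyloxy)-2-[3,5-bis(benzyloxy)phenyl]-5-methoxybenzofuran-4-yl}-3-methylbutan-2-ol F5 as a racemate.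
- Dess–Martin periodinane in CH2Cl2 oxidises F5 to 17.

Step 9.
- The tertiary allyl ether may ionise on heating and lose isoprene, returning the phenol.
- The first-formed ortho-prenylphenol may go on to an abnormal Claisen shift or cyclise to a chroman.

The fallback sets out from 9 and comes back at 15. It replaces steps 7–10 with an unsubstituted allyl group that is extended later.
- Allyl bromide and K2CO3 give 5-(allyloxy)-6-(benzyloxy)-2-[3,5-bis(benzyloxy)phenyl]benzofuran F6.
- The robust parent Claisen rearrangement (PhNEt2, 190 °C) gives 4-allyl-6-(benzyloxy)-2-[3,5-bis(benzyloxy)phenyl]benzofuran-5-ol F7.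
- MeI and K2CO3 give 4-allyl-6-(benzyloxy)-2-[3,5-bis(benzyloxy)phenyl]-5-methoxybenzofuran F8.
- Cross-metathesis with excess 2-methylbut-2-ene (second-generation Grubbs catalyst, CH2Cl2, 40 °C) converts the allyl group into the prenyl group of 15.

**Further compounds**
F1 | step 5 | diethyl 1-[3,5-bis(benzyloxy)phenyl]ethenyl phosphate | C=C(OP(=O)(OCC)OCC)c1cc(OCc2ccccc2)cc(OCc2ccccc2)c1
F2 | step 5 | 1,3-bis(benzyloxy)-5-ethynylbenzene | C#Cc1cc(OCc2ccccc2)cc(OCc2ccccc2)c1
F3 | step 5 | 1-(benzyloxy)-4-{[3,5-bis(benzyloxy)phenyl]ethynyl}-5-bromo-2-(methoxymethoxy)benzene | COCOc1cc(C#Cc2cc(OCc3ccccc3)cc(OCc3ccccc3)c2)c(Br)cc1OCc1ccccc1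
F4 | step 5 | 5-(benzyloxy)-2-{[3,5-bis(benzyloxy)phenyl]ethynyl}-4-(methoxymethoxy)phenol | COCOc1cc(C#Cc2cc(OCc3ccccc3)cc(OCc3ccccc3)c2)c(O)cc1OCc1ccccc1
F5 | step 12 | 1-{6-(benzyloxy)-2-[3,5-bis(benzyloxy)phenyl]-5-methoxybenzofuran-4-yl}-3-methylbutan-2-ol (racemic) | COc1c(OCc2ccccc2)cc2oc(-c3cc(OCc4ccccc4)cc(OCc4ccccc4)c3)cc2c1CC(O)C(C)C
F6 | step 9 | 5-(allyloxy)-6-(benzyloxy)-2-[3,5-bis(benzyloxy)phenyl]benzofuran | C=CCOc1cc2cc(-c3cc(OCc4ccccc4)cc(OCc4ccccc4)c3)oc2cc1OCc1ccccc1
F7 | step 9 | 4-allyl-6-(benzyloxy)-2-[3,5-bis(benzyloxy)phenyl]benzofuran-5-ol | C=CCc1c(O)c(OCc2ccccc2)cc2oc(-c3cc(OCc4ccccc4)cc(OCc4ccccc4)c3)cc12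
F8 | step 9 | 4-allyl-6-(benzyloxy)-2-[3,5-bis(benzyloxy)phenyl]-5-methoxybenzofuran | COc1c(OCc2ccccc2)cc2oc(-c3cc(OCc4ccccc4)cc(OCc4ccccc4)c3)cc2c1CC=C
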